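**Retrosynthetic overview**
1. 5 ⇒ 4: the two 3-O-galloyl esters stay on until the end and are removed enzymatically. They come with the starting material and help organise the coupling.
2. 4 ⇒ 3 ⇒ 2 + 2: the only C–C disconnection is the central ring B–ring B bond (C2′–C2′). Both carbons are donor carbons of a pyrogallol. Two-electron oxidation turns ring B into a hydroxy-ortho-quinone whose CH terminus is an acceptor (a vinylogous enolonium equivalent). No halide, boron or protecting group is needed.
3. 2 ⇒ 1: EGCG, the bulk catechin of green tea, supplies all four sp3 centres (2R,3R twice).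
4. Ring order: rings A, C and B of both halves are bought with 1. The only ring formed is the five-membered hemiketal ring of 3. It holds the new stereochemical information at an sp3 methine and opens on reduction, passing that information to the axis.

Assumption: the given SMILES cannot show the biaryl axis, so theasinensin C is taken as the aR (M) atropisomer (the aS isomer is theasinensin E), and 4 and 5 are written without an axis descriptor.

**Route**

Step 1
Reactants: 1 (−)-epigallocatechin 3-O-gallate (EGCG), two molecules
Product: 4 theasinensin A (aR), via EGCG ortho-quinone 2 (not isolated), via dehydrotheasinensin A 3 (not isolated)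
Conditions: CuCl2·2H2O (2.5 equiv per 1), H2O (0.02 M), 20 °C, 12 h; then L-ascorbic acid (3 equiv per 1), N2, 80 °C, 20 min, same flask; Sephadex LH-20 (H2O → EtOH → aq. acetone)
Reagents that add atoms: none
Why: Biomimetic oxidative phenol coupling through an ortho-quinone: divalent copper removes two electrons only from the electron-rich pyrogallol ring B (the ester-deactivated galloyl ring and the resorcinol-type ring A cannot compete), so the ring B CH carbon that is a donor in 1 becomes the acceptor terminus of the dienone in 2 and takes up the enol carbon of a second molecule of 2 in a vinylogous Michael addition; the partners stack face to face in water (ring A and galloyl over ring B), which gives one methine epimer of 3 (hemiketal plus one molecule of solvent water that leaves again), and ascorbic acid then reduces and rearomatises 3 with central-to-axial chirality transfer to the aR biaryl, while the HCl formed keeps the pH near 2 to 3, where the methine of 3 and C2 of the chromans do not epimerise.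

Step 2
Reactants: 4 theasinensin A
Product: 5 theasinensin C (target)
Conditions: tannase (tannin acyl hydrolase, Aspergillus oryzae), acetate buffer pH 5.5, N2, 37 °C, 4 h; Sephadex LH-20
Reagents that add atoms: none
Why: Enzymatic ester hydrolysis with acyl–oxygen cleavage is specific for galloyl esters and runs at pH 5.5 and 37 °C, so the C3–O bonds and all four sp3 centres are untouched, base-triggered C2 epimerisation and autoxidation of the pyrogallol rings are avoided, and the tetra-ortho-substituted axis cannot rotate.

**Compound list**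
1 | (−)-epigallocatechin 3-O-gallate (EGCG), (2R,3R)-5,7-dihydroxy-2-(3,4,5-trihydroxyphenyl)chroman-3-yl 3,4,5-trihydroxybenzoate | Oc1cc(O)c2c(c1)O[C@H](c1cc(O)c(O)c(O)c1)[C@H](OC(=O)c1cc(O)c(O)c(O)c1)C2 | starting material
2 | EGCG ortho-quinone: 1 with ring B oxidised to the 5′-hydroxy-3′,4′-ortho-benzoquinone, 2R,3R unchanged | Oc1cc(O)c2c(c1)O[C@H](C1=CC(=O)C(=O)C(O)=C1)[C@H](OC(=O)c1cc(O)c(O)c(O)c1)C2 | intermediate
3 | dehydrotheasinensin A: C2′–C2′-linked dimer of 2 plus one H2O. One ring B is aromatic. The other is a cyclohexenone (C5′=O, C1′=C6′) with a gem-diol at C4′ and a hemiketal at C3′ closed by the 3′-O of the aromatic ring B (cis-fused dihydrobenzofuran). The sp3 methine C2′ is drawn 2′S,3′R, the configuration that correlates by least motion with the aR axis | Oc1cc(O)c2c(c1)O[C@H](C1=CC(=O)C(O)(O)[C@]3(O)Oc4c(O)c(O)cc([C@H]5Oc6cc(O)cc(O)c6C[C@H]5OC(=O)c5cc(O)c(O)c(O)c5)c4[C@H]13)[C@H](OC(=O)c1cc(O)c(O)c(O)c1)C2 | intermediate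
4 | theasinensin A: aR biaryl dimer of EGCG joined ring B C2′ to ring B C2′, all chroman centres 2R,3R | Oc1cc(O)c2c(c1)O[C@H](c1cc(O)c(O)c(O)c1-c1c([C@H]3Oc4cc(O)cc(O)c4C[C@H]3OC(=O)c3cc(O)c(O)c(O)c3)cc(O)c(O)c1O)[C@H](OC(=O)c1cc(O)c(O)c(O)c1)C2 | intermediate
5 | theasinensin C: aR biaryl dimer of (−)-epigallocatechin joined ring B C2′ to ring B C2′, all chroman centres 2R,3R | Oc1cc(O)c2c(c1)O[C@H](c1cc(O)c(O)c(O)c1-c1c([C@H]3Oc4cc(O)cc(O)c4C[C@H]3O)cc(O)c(O)c1O)[C@H](O)C2 | target

**Totals and risks**
Total step count: 2. Longest linear sequence: 2. The route has only two steps, so both are ranked and no third one can be named.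

Most likely to fail, first place: step 1.
- The dimerisation of 2 may be diverted. The galloyl ring can act as a competing partner, and benzotropolone or oolongtheanin-type products can form.
- The methine of 3 may enolise before reduction, which erodes the axis toward the aS isomer.
- Ascorbic acid may add to 3 instead of reducing it.

The fallback changes the order of events, the coupling substrate and the kind of oxidant. It sets out from 1. The galloyl ester is removed first with tannase (pH 5.5, 37 °C) to give (−)-epigallocatechin F1. This is oxidised with O2 and a polyphenol oxidase (mushroom tyrosinase, pH 5.5, 20 °C). EGC ortho-quinone F2 therefore forms slowly, at low stationary concentration, with no galloyl ring present. It dimerises and hydrates to dehydrotheasinensin C F3. After ultrafiltration of the enzyme, the solution is free of metal salts. It is acidified to pH 3 and reduced with ascorbic acid under N2. The fallback comes back to the route at 5 and makes step 2 unnecessary.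

Second place: step 2. The two esters sit next to the tetra-ortho-substituted biaryl and may be poor enzyme substrates, and gallic acid may inhibit the enzyme.

The fallback replaces hydrolysis by reductive ester cleavage under transient protection. No phenolate forms, so the quinone-methide path to C2 epimerisation is closed. It sets out from 4. N,O-bis(trimethylsilyl)acetamide in THF at 50 °C gives hexadeca-O-trimethylsilyl theasinensin A F4. Then i-Bu2AlH (6 equiv, toluene/THF, −78 to −20 °C) reduces both galloyl esters to give deca-O-trimethylsilyl theasinensin C F5. Work-up with citric acid in aqueous MeOH strips all aryl silyl ethers. The fallback comes back to the route at 5.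

**Further compounds**
F1 | step 1 | (−)-epigallocatechin (2R,3R) | Oc1cc(O)c2c(c1)O[C@H](c1cc(O)c(O)c(O)c1)[C@H](O)C2
F2 | step 1 | EGC ortho-quinone (ring B 5′-hydroxy-3′,4′-ortho-benzoquinone, 2R,3R) | Oc1cc(O)c2c(c1)O[C@H](C1=CC(=O)C(=O)C(O)=C1)[C@H](O)C2
F3 | step 1 | dehydrotheasinensin C (hydrated hemiketal form, core as in 3, free 3-OH groups) | Oc1cc(O)c2c(c1)O[C@H](C1=CC(=O)C(O)(O)[C@]3(O)Oc4c(O)c(O)cc([C@H]5Oc6cc(O)cc(O)c6C[C@H]5O)c4[C@H]13)[C@H](O)C2
F4 | step 2 | hexadeca-O-trimethylsilyl theasinensin A (all sixteen phenols silylated, aR) | C[Si](C)(C)Oc1cc(O[Si](C)(C)C)c2c(c1)O[C@H](c1cc(O[Si](C)(C)C)c(O[Si](C)(C)C)c(O[Si](C)(C)C)c1-c1c([C@H]3Oc4cc(O[Si](C)(C)C)cc(O[Si](C)(C)C)c4C[C@H]3OC(=O)c3cc(O[Si](C)(C)C)c(O[Si](C)(C)C)c(O[Si](C)(C)C)c3)cc(O[Si](C)(C)C)c(O[Si](C)(C)C)c1O[Si](C)(C)C)[C@H](OC(=O)c1cc(O[Si](C)(C)C)c(O[Si](C)(C)C)c(O[Si](C)(C)C)c1)C2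
F5 | step 2 | deca-O-trimethylsilyl theasinensin C (all ten phenols silylated, free 3-OH groups, aR) | C[Si](C)(C)Oc1cc(O[Si](C)(C)C)c2c(c1)O[C@H](c1cc(O[Si](C)(C)C)c(O[Si](C)(C)C)c(O[Si](C)(C)C)c1-c1c([C@H]3Oc4cc(O[Si](C)(C)C)cc(O[Si](C)(C)C)c4C[C@H]3O)cc(O[Si](C)(C)C)c(O[Si](C)(C)C)c1O[Si](C)(C)C)[C@H](O)C2
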